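**Retrosynthetic overview**
1. Target 22 ⇐ diol ketone 19 (both angelates put on, C4–O unmasked last); the C11 methyl comes from cuprate addition to tricyclic enone 18.
2. Third ring (cyclohexenone C1, C8–C11) ⇐ intramolecular aldol condensation of the acetyl/formyl pair carried by cycloadduct 16.
3. First two rings, formed together (cyclobutane and seven-membered ring; bonds C1–C7 and C2–C8) ⇐ crossed intramolecular enone–olefin [2+2] photocycloaddition of acyclic dienone 15.
4. 15 ⇐ Nozaki–Hiyama–Kishi union of aldehyde 9 with Z-vinyl iodide 13; 9 ⇐ (S)-glyceraldehyde acetonide by indium-mediated reverse prenylation and cross-metathesis with methyl vinyl ketone.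

Assumption: tricyclic compounds are numbered as tricyclo[5.4.0.0^{2,8}]undecan-9-one (cyclobutane C1/C2/C8/C7; ketone bridge C9–C11; oxygenated bridge C3–C6), acyclic compounds by their own IUPAC locants, and 1, 2, 7, 10 and 20 are bought.

**Step 1**
Reactants: 1 (S)-2,2-dimethyl-1,3-dioxolane-4-carbaldehyde; 2 1-bromo-3-methylbut-2-ene
Product: 4 (2S,3S)-4,4-dimethylhex-5-ene-1,2,3-triol, via (S)-2,3-dihydroxypropanal 3 (not isolated)
Conditions: 80% aq. AcOH, 40 °C; evaporate; In, THF–H2O, rt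
Reagents that add atoms: none
Why: Acetonide hydrolysis then Barbier-type indium-mediated reverse prenylation in water; the free α-hydroxyl chelates indium (Cram-chelate), so the prenyl γ-carbon adds to give the 2,3-syn triol (new C3, S) together with the CMe2 and vinyl groups.

**Step 2**
Reactants: 4 (2S,3S)-4,4-dimethylhex-5-ene-1,2,3-triol
Product: 5 (2S,3S)-1,2-bis[(tert-butyldimethylsilyl)oxy]-4,4-dimethylhex-5-en-3-ol
Conditions: TBSCl (2.2 equiv), imidazole, DMF, 0 °C
Reagents that add atoms: tert-butyldimethylsilyl chloride, CC(C)(C)[Si](C)(C)Cl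
Why: Silyl ether formation under steric control; the primary and the C2 hydroxyl react, the neopentyl C3 hydroxyl next to CMe2 does not.

**Step 3**
Reactants: 5 (2S,3S)-1,2-bis[(tert-butyldimethylsilyl)oxy]-4,4-dimethylhex-5-en-3-ol
Product: 6 (2S,3S)-2-[(tert-butyldimethylsilyl)oxy]-4,4-dimethylhex-5-ene-1,3-diol
Conditions: HF·pyridine, pyridine, THF, 0 °C
Reagents that add atoms: none
Why: Selective desilylation; the primary TBS ether is cleaved much faster than the secondary one, and acidic conditions avoid silyl migration.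

**Step 4**
Reactants: 6 (2S,3S)-2-[(tert-butyldimethylsilyl)oxy]-4,4-dimethylhex-5-ene-1,3-diol; 7 but-3-en-2-one
Product: 8 (3E,6S,7S)-7-[(tert-butyldimethylsilyl)oxy]-6,8-dihydroxy-5,5-dimethyloct-3-en-2-one
Conditions: Hoveyda–Grubbs II (5 mol%), 7 (4 equiv), CH2Cl2, 40 °C
Reagents that add atoms: none
Why: Olefin cross-metathesis of the hindered vinyl group (on a quaternary carbon, no homodimerisation) with methyl vinyl ketone gives the E-enone.

**Step 5**
Reactants: 8 (3E,6S,7S)-7-[(tert-butyldimethylsilyl)oxy]-6,8-dihydroxy-5,5-dimethyloct-3-en-2-one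
Product: 9 (2R,3S,5E)-2-[(tert-butyldimethylsilyl)oxy]-3-hydroxy-4,4-dimethyl-7-oxooct-5-enal
Conditions: TEMPO (10 mol%), PhI(OAc)2, CH2Cl2, rt
Reagents that add atoms: none
Why: TEMPO/PhI(OAc)2 oxidation is selective for the primary alcohol over the neopentyl secondary one and leaves the α-silyloxy stereocenter untouched.

**Step 6**
Reactants: 10 but-2-yn-1-ol
Product: 11 (Z)-3-iodobut-2-en-1-ol
Conditions: Red-Al, THF, 0 °C → rt; I2, −78 °C
Reagents that add atoms: iodine, II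
Why: Hydroxyl-directed trans-hydroalumination puts aluminium on C3, and iodinolysis with retention gives the Z-vinyl iodide.

**Step 7**
Reactants: 11 (Z)-3-iodobut-2-en-1-ol
Product: 13 (Z)-1,1-diethoxy-3-iodobut-2-ene, via (Z)-3-iodobut-2-enal 12 (not isolated)
Conditions: MnO2, CH2Cl2, rt; filter; HC(OEt)3, PPTS (cat.), rt
Reagents that add atoms: triethyl orthoformate, CCOC(OCC)OCC
Why: Allylic MnO2 oxidation followed at once by orthoformate acetalisation masks the isomerisation-prone Z-enal with its geometry intact.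

**Step 8**
Reactants: 9 (2R,3S,5E)-2-[(tert-butyldimethylsilyl)oxy]-3-hydroxy-4,4-dimethyl-7-oxooct-5-enal; 13 (Z)-1,1-diethoxy-3-iodobut-2-ene
Product: 14 (3E,6S,7S,8S,9Z)-7-[(tert-butyldimethylsilyl)oxy]-11,11-diethoxy-6,8-dihydroxy-5,5,9-trimethylundeca-3,9-dien-2-one
Conditions: CrCl2, NiCl2 (cat.), DMSO, rt
Reagents that add atoms: none
Why: Nozaki–Hiyama–Kishi coupling is chemoselective for the aldehyde and retains the Z geometry; Felkin–Anh addition anti to the α-OTBS group, reinforced by 1,3-anti induction from the β-hydroxyl, sets C8 (S).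

**Step 9**
Reactants: 14 (3E,6S,7S,8S,9Z)-7-[(tert-butyldimethylsilyl)oxy]-11,11-diethoxy-6,8-dihydroxy-5,5,9-trimethylundeca-3,9-dien-2-one
Product: 15 (3E,6S,7S,8S,9Z)-7-[(tert-butyldimethylsilyl)oxy]-11,11-diethoxy-5,5,9-trimethyl-6,8-bis[(trimethylsilyl)oxy]undeca-3,9-dien-2-one
Conditions: TMSCl, imidazole, CH2Cl2, 0 °C
Reagents that add atoms: chlorotrimethylsilane, C[Si](C)(C)Cl
Why: Silylation of both free hydroxyls prevents hemiketal formation with the enone and cyclic-acetal formation at C8–OH, and leaves H8 as the only small allylic substituent.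

**Step 10**
Reactants: 15 (3E,6S,7S,8S,9Z)-7-[(tert-butyldimethylsilyl)oxy]-11,11-diethoxy-5,5,9-trimethyl-6,8-bis[(trimethylsilyl)oxy]undeca-3,9-dien-2-one
Product: 16 1-[3-[(tert-butyldimethylsilyl)oxy]-8-(diethoxymethyl)-1,5,5-trimethyl-2,4-bis[(trimethylsilyl)oxy]bicyclo[4.1.1]octan-7-yl]ethan-1-one (C1–C6 configured as C2–C7 of 22; acetyl anti and CH(OEt)2 syn to the four-carbon bridge)
Conditions: hν (350 nm), degassed MeCN (2 mM), rt
Reagents that add atoms: none
Why: Proposed new method: n→π* excitation gives the enone triplet, whose β-carbon (C4) adds 7-endo to the less substituted alkene terminus (C10) to leave a tertiary radical at C9 that collapses with the α-keto radical at C3, giving the crossed bicyclo[4.1.1]octane because the 6-exo mode would have to join the neopentyl C4 to the fully substituted C9; A(1,3) strain from the Z-acetal holds H8 in the alkene plane so the tether reaches one face only, which fixes the ring carbons relative to C6–C8; the closest known reaction type is the substituent-directed crossed intramolecular enone–olefin [2+2] photocycloaddition of 1-acyl-1,6-heptadienes, here on a tether one carbon longer.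

**Step 11**
Reactants: 16 1-[3-[(tert-butyldimethylsilyl)oxy]-8-(diethoxymethyl)-1,5,5-trimethyl-2,4-bis[(trimethylsilyl)oxy]bicyclo[4.1.1]octan-7-yl]ethan-1-one
Product: 18 4-[(tert-butyldimethylsilyl)oxy]-3,5-dihydroxy-2,6,6-trimethyltricyclo[5.4.0.0^{2,8}]undec-10-en-9-one (stereocentres as in 22), via 7-acetyl-3-[(tert-butyldimethylsilyl)oxy]-2,4-dihydroxy-1,5,5-trimethylbicyclo[4.1.1]octane-8-carbaldehyde 17 (not isolated)
Conditions: PPTS, acetone–H2O, 40 °C; concentrate; pyrrolidine, AcOH, PhMe, 60 °C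
Reagents that add atoms: none
Why: Acetal/TMS hydrolysis, then enamine-mediated intramolecular aldol condensation; the formyl-bearing carbon epimerises via the enamine, only the epimer with the formyl group anti to the four-carbon bridge can close the bicyclo[3.1.1]heptenone, and dehydration makes closure irreversible (TBS stays on the least hindered oxygen).

**Step 12**
Reactants: 18 4-[(tert-butyldimethylsilyl)oxy]-3,5-dihydroxy-2,6,6-trimethyltricyclo[5.4.0.0^{2,8}]undec-10-en-9-one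
Product: 19 4-[(tert-butyldimethylsilyl)oxy]-3,5-dihydroxy-2,6,6,11-tetramethyltricyclo[5.4.0.0^{2,8}]undecan-9-one (all stereocentres as in 22)
Conditions: Me2CuLi (4 equiv, from MeLi and CuI), Et2O–THF, −78 → −30 °C; aq. NH4Cl
Reagents that add atoms: lithium dimethylcuprate, [Li+].C[Cu-]C
Why: Gilman cuprate conjugate addition; methyl is delivered to the enone face opposite the C2 bridge, whose methyl overhangs the other face (as in apoverbenone), setting C11 (R).

**Step 13**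
Reactants: 19 4-[(tert-butyldimethylsilyl)oxy]-3,5-dihydroxy-2,6,6,11-tetramethyltricyclo[5.4.0.0^{2,8}]undecan-9-one; 20 (Z)-2-methylbut-2-enoic acid (angelic acid)
Product: 21 4-[(tert-butyldimethylsilyl)oxy]-2,6,6,11-tetramethyl-9-oxotricyclo[5.4.0.0^{2,8}]undecane-3,5-diyl bis[(2Z)-2-methylbut-2-enoate] (the 4-O-TBS ether of 22)
Conditions: 20 (6 equiv), 2,4,6-Cl3C6H2COCl (6 equiv), Et3N, PhMe, rt, 2 h; then 19, 80 °C
Reagents that add atoms: (Z)-2-methylbut-2-enoic acid (angelic acid; the second equivalent of 20, one angeloyl group per hydroxyl), C/C=C(/C)C(=O)O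
Why: Yamaguchi-type mixed-anhydride esterification without DMAP, in which two equivalents of 20 are consumed (one per hydroxyl), acylates both free neopentylic hydroxyls while keeping the Z (angelate) geometry; O4 is blocked as its TBS ether.

**Step 14**
Reactants: 21 4-[(tert-butyldimethylsilyl)oxy]-2,6,6,11-tetramethyl-9-oxotricyclo[5.4.0.0^{2,8}]undecane-3,5-diyl bis[(2Z)-2-methylbut-2-enoate]
Product: 22 (1S,2R,3S,4R,5S,7S,8R,11R)-4-hydroxy-2,6,6,11-tetramethyl-9-oxotricyclo[5.4.0.0^{2,8}]undecane-3,5-diyl bis[(2Z)-2-methylbut-2-enoate] (CNP0303821.1)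
Conditions: HF·pyridine, THF, 0 °C → rt
Reagents that add atoms: none
Why: Fluoride desilylation under acidic conditions frees the C4 hydroxyl without acyl migration or angelate isomerisation.

**Compound list**
1 | (S)-2,2-dimethyl-1,3-dioxolane-4-carbaldehyde | O=C[C@H]1OC(C)(C)OC1 | starting material
2 | 1-bromo-3-methylbut-2-ene | CC(C)=CCBr | starting material
3 | (S)-2,3-dihydroxypropanal | O=C[C@@H](O)CO | intermediate
4 | (2S,3S)-4,4-dimethylhex-5-ene-1,2,3-triol | C=CC(C)(C)[C@H](O)[C@@H](O)CO | intermediate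
5 | (2S,3S)-1,2-bis[(tert-butyldimethylsilyl)oxy]-4,4-dimethylhex-5-en-3-ol | C=CC(C)(C)[C@H](O)[C@@H](O[Si](C)(C)C(C)(C)C)CO[Si](C)(C)C(C)(C)C | intermediate
6 | (2S,3S)-2-[(tert-butyldimethylsilyl)oxy]-4,4-dimethylhex-5-ene-1,3-diol | C=CC(C)(C)[C@H](O)[C@@H](O[Si](C)(C)C(C)(C)C)CO | intermediate
7 | but-3-en-2-one | C=CC(C)=O | starting material
8 | (3E,6S,7S)-7-[(tert-butyldimethylsilyl)oxy]-6,8-dihydroxy-5,5-dimethyloct-3-en-2-one | CC(=O)/C=C/C(C)(C)[C@H](O)[C@@H](O[Si](C)(C)C(C)(C)C)CO | intermediate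
9 | (2R,3S,5E)-2-[(tert-butyldimethylsilyl)oxy]-3-hydroxy-4,4-dimethyl-7-oxooct-5-enal | CC(=O)/C=C/C(C)(C)[C@H](O)[C@@H](O[Si](C)(C)C(C)(C)C)C=O | intermediate
10 | but-2-yn-1-ol | CC#CCO | starting material
11 | (Z)-3-iodobut-2-en-1-ol | C/C(I)=C/CO | intermediate
12 | (Z)-3-iodobut-2-enal | C/C(I)=C/C=O | intermediate
13 | (Z)-1,1-diethoxy-3-iodobut-2-ene | C/C(I)=C/C(OCC)OCC | intermediate
14 | (3E,6S,7S,8S,9Z)-7-[(tert-butyldimethylsilyl)oxy]-11,11-diethoxy-6,8-dihydroxy-5,5,9-trimethylundeca-3,9-dien-2-one | CC(=O)/C=C/C(C)(C)[C@H](O)[C@@H](O[Si](C)(C)C(C)(C)C)[C@@H](O)/C(C)=C\C(OCC)OCC | intermediate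
15 | (3E,6S,7S,8S,9Z)-7-[(tert-butyldimethylsilyl)oxy]-11,11-diethoxy-5,5,9-trimethyl-6,8-bis[(trimethylsilyl)oxy]undeca-3,9-dien-2-one | CC(=O)/C=C/C(C)(C)[C@H](O[Si](C)(C)C)[C@@H](O[Si](C)(C)C(C)(C)C)[C@@H](O[Si](C)(C)C)/C(C)=C\C(OCC)OCC | intermediate
16 | 1-[3-[(tert-butyldimethylsilyl)oxy]-8-(diethoxymethyl)-1,5,5-trimethyl-2,4-bis[(trimethylsilyl)oxy]bicyclo[4.1.1]octan-7-yl]ethan-1-one | C[Si](C)(C)O[C@@H]1[C@@H](O[Si](C)(C)C(C)(C)C)[C@@H](O[Si](C)(C)C)[C@]2(C)[C@H](C(OCC)OCC)[C@@H]([C@H]2C(C)=O)C1(C)C | intermediate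
17 | 7-acetyl-3-[(tert-butyldimethylsilyl)oxy]-2,4-dihydroxy-1,5,5-trimethylbicyclo[4.1.1]octane-8-carbaldehyde | O[C@@H]1[C@@H](O[Si](C)(C)C(C)(C)C)[C@@H](O)[C@]2(C)[C@H](C=O)[C@@H]([C@H]2C(C)=O)C1(C)C | intermediate
18 | 4-[(tert-butyldimethylsilyl)oxy]-3,5-dihydroxy-2,6,6-trimethyltricyclo[5.4.0.0^{2,8}]undec-10-en-9-one | O[C@@H]1[C@@H](O[Si](C)(C)C(C)(C)C)[C@@H](O)[C@]2(C)[C@@H]3[C@@H]([C@H]2C(=O)C=C3)C1(C)C | intermediate
19 | 4-[(tert-butyldimethylsilyl)oxy]-3,5-dihydroxy-2,6,6,11-tetramethyltricyclo[5.4.0.0^{2,8}]undecan-9-one | O[C@@H]1[C@@H](O[Si](C)(C)C(C)(C)C)[C@@H](O)[C@]2(C)[C@@H]3[C@@H]([C@H]2C(=O)C[C@H]3C)C1(C)C | intermediate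
20 | (Z)-2-methylbut-2-enoic acid (angelic acid) | C/C=C(/C)C(=O)O | starting material
21 | 4-[(tert-butyldimethylsilyl)oxy]-2,6,6,11-tetramethyl-9-oxotricyclo[5.4.0.0^{2,8}]undecane-3,5-diyl bis[(2Z)-2-methylbut-2-enoate] | C/C=C(/C)C(=O)O[C@@H]1[C@@H](O[Si](C)(C)C(C)(C)C)[C@@H](OC(=O)/C(C)=C\C)[C@]2(C)[C@@H]3[C@@H]([C@H]2C(=O)C[C@H]3C)C1(C)C | intermediate
22 | (1S,2R,3S,4R,5S,7S,8R,11R)-4-hydroxy-2,6,6,11-tetramethyl-9-oxotricyclo[5.4.0.0^{2,8}]undecane-3,5-diyl bis[(2Z)-2-methylbut-2-enoate] | C/C=C(/C)C(=O)O[C@@H]1[C@@H](O)[C@@H](OC(=O)/C(C)=C\C)[C@]2(C)[C@@H]3[C@@H]([C@H]2C(=O)C[C@H]3C)C1(C)C | target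

**Step count**
Total: 14 steps. Longest linear sequence: 12 steps (1–5, then 8–14).

**Steps most likely to fail**

Step 10 (the new photocycloaddition). The acyclic enone triplet is short-lived and may only E/Z-isomerise; the straight (6-exo) adduct or abstraction of H8 could also compete. Fallback, from 14 back to 18, with known reaction types: MnO2 oxidises the allylic C8 carbinol of 14 to the bis(enone) (3E,6S,7R,9Z)-7-[(tert-butyldimethylsilyl)oxy]-11,11-diethoxy-6-hydroxy-5,5,9-trimethylundeca-3,9-diene-2,8-dione F1. The anion-radical [2+2] cycloaddition of tethered bis(enones) (cathodic reduction or Co(dpm)2/PhSiH3) bonds β to β′ and then α to α′, which forces the same crossed connectivity and gives 7-acetyl-3-[(tert-butyldimethylsilyl)oxy]-8-(diethoxymethyl)-4-hydroxy-1,5,5-trimethylbicyclo[4.1.1]octan-2-one F2 (diastereomers separated). Hydroxyl-directed Me4NBH(OAc)3 reduction of the β-hydroxy ketone, 1,3-anti to the C4 hydroxyl, gives 1-[3-[(tert-butyldimethylsilyl)oxy]-8-(diethoxymethyl)-2,4-dihydroxy-1,5,5-trimethylbicyclo[4.1.1]octan-7-yl]ethan-1-one F3, which is put through the conditions of step 11 in place of 16 to give 18.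

Step 11 (closure of the strained bridged enone). The aldol equilibrium may be unfavourable, or the required epimerisation slow. Fallback, from 16 back to 18: make the closure irreversible by olefination. The acetyl methyl of 16 is deprotonated (LDA, −78 °C) and trapped with ClP(O)(OEt)2 as the enol phosphate diethyl 1-{3-[(tert-butyldimethylsilyl)oxy]-8-(diethoxymethyl)-1,5,5-trimethyl-2,4-bis[(trimethylsilyl)oxy]bicyclo[4.1.1]octan-7-yl}ethenyl phosphate F4. A second equivalent of LDA induces the known 1,3-phosphorus shift to the β-ketophosphonate diethyl (2-{3-[(tert-butyldimethylsilyl)oxy]-8-(diethoxymethyl)-1,5,5-trimethyl-2,4-bis[(trimethylsilyl)oxy]bicyclo[4.1.1]octan-7-yl}-2-oxoethyl)phosphonate F5. Unmasking (PPTS, wet acetone) and intramolecular Horner–Wadsworth–Emmons olefination (Ba(OH)2, wet THF), which also epimerises the formyl-bearing carbon, gives 18.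

Step 13 (double acylation of two neopentylic hydroxyls). It may stall at a mono-ester, or angelate may isomerise to tiglate on forcing. Fallback, from 19 back to 21: build the Z-enoates after the esters are on. Both hydroxyls of 19 are esterified with the small, unconjugated 2-[bis(2,2,2-trifluoroethoxy)phosphoryl]propanoic acid (2 equiv incorporated; DCC, DMAP) to give 4-[(tert-butyldimethylsilyl)oxy]-2,6,6,11-tetramethyl-9-oxotricyclo[5.4.0.0^{2,8}]undecane-3,5-diyl bis{2-[bis(2,2,2-trifluoroethoxy)phosphoryl]propanoate} F6 (epimers at the phosphonate carbons). Still–Gennari olefination with acetaldehyde (KHMDS, 18-crown-6, THF, −78 °C) then gives 21.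

**Further compounds**
F1 | step 10 | (3E,6S,7R,9Z)-7-[(tert-butyldimethylsilyl)oxy]-11,11-diethoxy-6-hydroxy-5,5,9-trimethylundeca-3,9-diene-2,8-dione | CC(=O)/C=C/C(C)(C)[C@H](O)[C@@H](O[Si](C)(C)C(C)(C)C)C(=O)/C(C)=C\C(OCC)OCC
F2 | step 10 | 7-acetyl-3-[(tert-butyldimethylsilyl)oxy]-8-(diethoxymethyl)-4-hydroxy-1,5,5-trimethylbicyclo[4.1.1]octan-2-one | O[C@@H]1[C@@H](O[Si](C)(C)C(C)(C)C)C(=O)[C@]2(C)[C@H](C(OCC)OCC)[C@@H]([C@H]2C(C)=O)C1(C)C
F3 | step 10 | 1-[3-[(tert-butyldimethylsilyl)oxy]-8-(diethoxymethyl)-2,4-dihydroxy-1,5,5-trimethylbicyclo[4.1.1]octan-7-yl]ethan-1-one | O[C@@H]1[C@@H](O[Si](C)(C)C(C)(C)C)[C@@H](O)[C@]2(C)[C@H](C(OCC)OCC)[C@@H]([C@H]2C(C)=O)C1(C)C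
F4 | step 11 | diethyl 1-{3-[(tert-butyldimethylsilyl)oxy]-8-(diethoxymethyl)-1,5,5-trimethyl-2,4-bis[(trimethylsilyl)oxy]bicyclo[4.1.1]octan-7-yl}ethenyl phosphate | C[Si](C)(C)O[C@@H]1[C@@H](O[Si](C)(C)C(C)(C)C)[C@@H](O[Si](C)(C)C)[C@]2(C)[C@H](C(OCC)OCC)[C@@H]([C@H]2C(=C)OP(=O)(OCC)OCC)C1(C)C
F5 | step 11 | diethyl (2-{3-[(tert-butyldimethylsilyl)oxy]-8-(diethoxymethyl)-1,5,5-trimethyl-2,4-bis[(trimethylsilyl)oxy]bicyclo[4.1.1]octan-7-yl}-2-oxoethyl)phosphonate | C[Si](C)(C)O[C@@H]1[C@@H](O[Si](C)(C)C(C)(C)C)[C@@H](O[Si](C)(C)C)[C@]2(C)[C@H](C(OCC)OCC)[C@@H]([C@H]2C(=O)CP(=O)(OCC)OCC)C1(C)C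
F6 | step 13 | 4-[(tert-butyldimethylsilyl)oxy]-2,6,6,11-tetramethyl-9-oxotricyclo[5.4.0.0^{2,8}]undecane-3,5-diyl bis{2-[bis(2,2,2-trifluoroethoxy)phosphoryl]propanoate} | CC(C(=O)O[C@@H]1[C@@H](O[Si](C)(C)C(C)(C)C)[C@@H](OC(=O)C(C)P(=O)(OCC(F)(F)F)OCC(F)(F)F)[C@]2(C)[C@@H]3[C@@H]([C@H]2C(=O)C[C@H]3C)C1(C)C)P(=O)(OCC(F)(F)F)OCC(F)(F)F
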